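## Structural features

The target is a 1-tetralone. A 6,7-dimethoxybenzo ring (ring A) is fused to a cyclohexanone (ring B: C1 to C4, C4a, C8a), with a 3-hydroxy-4-methoxyphenyl group (ring C) at C4 and methyl groups at C2 and C3. C2, C3 and C4 are contiguous stereocentres, (2S,3R,4R): the two methyls are trans, and the C3 methyl is cis to the C4 aryl group. C2 is alpha to the ketone and can be equilibrated. Its epimer would place the 2-methyl syn-axial to the pseudo-axial aryl group, so the required 2,3-trans arrangement is the thermodynamic one. C3 (beta to the ketone) and C4 (doubly benzylic) have no such handle, so their cis relationship and absolute configuration must be set kinetically and then preserved. Fragile points are the free phenol, the oxidisable C4–H bond (over-oxidation leads towards a naphthol), the electron-rich rings and alkene precursors towards electrophiles, and C2 towards base. The real difficulty is the absolute configuration at C3, which is remote from any directing group. The key step exploits two facts: C2 becomes a stabilised, chelatable radical once it carries a temporary ester next to the C1 ketone, and C4 bears both ring A and ring C. A C3=C4 alkene therefore accepts the C2 radical at C3, closing ring B through the C2–C3 bond, and leaves a diarylmethyl radical at C4 for a face-selective hydrogen transfer.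

## Logic of the disconnections

19 ⇒ 18. The O–CH2Ph bond on the ring C oxygen is cut, in the sense that a benzyl group is added. The phenol would not survive the organomagnesium, enolate and radical steps. The cut adds no skeletal simplicity but removes the only acidic, oxidisable group. It demands a final hydrogenolysis that spares the aryl ketone and the C4–H bond.

18 ⇒ 16. A methoxycarbonyl group is added at C2, so the bond cleaved in the forward direction is C2–CO2Me. The beta-keto ester gives the two-point binding site for a chiral Lewis acid and stabilises the C2 radical. The gain is that C2 need not be controlled, since it is reset thermodynamically when the ester leaves. The forward step must remove the ester without touching C3 or C4.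

16 ⇒ 15. The C2–C3 bond and the C4–H bond are cut. This opens ring B and removes all three stereocentres, leaving an achiral skeleton that is racemic only at the bromide carbon. The forward step must close 6-endo, take one face of the C2 radical, and deliver hydrogen to C4 anti to the C3 methyl. The alkene geometry of 15 is not a spectator. With the C2 face fixed by the chelate and a half-chair closure, the (Z)-isomer (methyl cis to ring A) places the methyl pseudo-axial and gives (3R). The (E)-isomer would give (3S), which becomes the enantiomeric series once the C2 ester is lost. 15 is therefore specified as the single (Z)-isomer, and an olefination of a diaryl ketone, which cannot control this geometry, is avoided.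

15 ⇒ 13. The C2–Br bond is cut. The forward bromination must select the beta-keto ester over the nucleophilic diarylalkene and the alkoxyarenes, which calls for a preformed enolate.

13 ⇒ 10 + 11. The C1–C2 bond is cut between the benzoate carbonyl and the propanoate alpha-carbon. This removes the three-carbon unit that carries C2, its methyl and the temporary ester. The forward crossed Claisen must overcome a hindered, electron-rich acceptor and must not isomerise the alkene.

10 ⇒ 7 + 8 (through 9). The C4–C4a bond between the alkene and ring A is cut. It is an sp2–sp2 bond whose formation by cross-coupling retains alkene geometry, so the (Z) geometry of 10 is inherited from 7. The molecule falls into two fragments of similar size. The forward step needs a hindered ortho-ester boron partner to couple without loss of geometry.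

7 ⇒ 5 ⇒ 2 + 3, and 2 ⇒ 1. The enol O–S bond is cut, then the aryl–acyl bond, then the O-benzyl bond. The geometry of 7 rests on the inherent preference of an aryl ethyl ketone for the enolate with methyl cis to oxygen. The forward steps are an enolate triflation that preserves this geometry, a ketone synthesis without over-addition, and a phenol alkylation. 1, 3, 8 and 11 are commercial.

## Other disconnections considered

Alternative 1: The cut is at C4a–C5 and C8–C8a, so ring A is built last. In the forward direction the enone (4-aryl-5,6-dimethylcyclohex-2-enone, A2) would react with 2,3-dimethoxybuta-1,3-diene (A3) under Me2AlCl in a Diels–Alder reaction. The product would be the cis-fused adduct A1, correctly named a 3,4,4a,5,8,8a-hexahydronaphthalen-1(2H)-one. Dehydrogenation of the bis(enol ether) ring would converge on 18. In its favour, the two new ring-fusion centres disappear on aromatisation, so the key step carries no stereochemical demand; on this point it is better than the chosen plan. It also needs no tin, and the number of operations after the key step (two) is equal. Against it, A2 already contains all three stereocentres, so the problem is postponed, not solved. Its C4 hydrogen is gamma to the enone and benzylic, hence prone to dienolisation. Cyclohexenones are sluggish dienophiles, and A3 is acid-sensitive under an aluminium Lewis acid. The oxidative aromatisation must also stop short of dehydrogenating ring B. Mechanistically it is a polar pericyclic step against a radical chain. In step economy it should be longer overall, because A2 needs its own asymmetric synthesis.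

Alternative 2: The cut is at C1–C2 and C3–C4, closing ring B by a [4+2] reaction. Irradiation of the 2-benzylbenzaldehyde A5 would give the hydroxy-o-quinodimethane. This would add endo to the (5R)-menthyloxybutenolide A6, anti to the menthyloxy group, to give the all-cis adduct A4. In its favour, two ring bonds and four stereocentres form at once. The C3/C4 cis relationship follows from the endo rule, and absolute control comes from an inexpensive auxiliary and not from a stoichiometric chiral magnesium complex; on predictability of C3/C4 it is at least the equal of the chosen plan. Against it, three carbons arrive at the wrong oxidation level. The lactone carbonyl carbon and the acetal carbon must each be reduced to a methyl group, C1 must be oxidised and C2 epimerised. That is about six operations after the key step, against two. Photoenolisation of dialkoxybenzaldehydes is less efficient, the geometry of the aryl-bearing dienol terminus decides C4, and photochemistry limits scale. On step economy the chosen plan is clearly better.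

Alternative 3: The cut is at C1–C2, with C3–H formed in the same step. The ortho-allylbenzaldehyde A8 would undergo endo hydroacylation with cationic monovalent rhodium, generated from [Rh(cod)Cl]2, a chiral bisphosphine and Na[B(3,5-(CF3)2C6H3)4]. The product would be the cis-3-methyl-4-aryl tetralone A7, and enolate methylation trans to the C3 methyl would reach 18. In its favour it is catalytic and fully atom-economical, with no tin, no perchlorate and no temporary ester; on these points it is better. The two operations after the key step are equal in number. Against it, A8 already carries the C4 stereocentre as a doubly benzylic, allylic methine. That centre must first be made enantiopure and can be lost by alkene migration into conjugation under a rhodium hydride. The catalyst then has to set C3 cis against any substrate bias, decarbonylation competes, and the key step creates only one stereocentre. The chosen plan sets C3 and C4 together from an achiral skeleton, which is why it is preferred despite its heavier reagents.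

Key step: step 7

Assumption: the sense of induction of the magnesium bis(oxazoline) chelate is assigned by analogy with related chelated beta-keto ester radicals; if the (S,S)-ligand favours the opposite face of the C2 radical, the (R,R)-ligand is used with no other change.

## Route

Step 1
Reactants: 1 5-bromo-2-methoxyphenol
Product: 2 2-(benzyloxy)-4-bromo-1-methoxybenzene
Conditions: BnBr, K2CO3, DMF, rt
Reagents that add atoms: benzyl bromide, BrCc1ccccc1
Why: Williamson ether synthesis; the phenoxide displaces bromide from benzyl bromide and the aryl bromide is inert under these conditions.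

Step 2
Reactants: 2 2-(benzyloxy)-4-bromo-1-methoxybenzene; 3 N-methoxy-N-methylpropanamide
Product: 5 1-[3-(benzyloxy)-4-methoxyphenyl]propan-1-one, via aryl Grignard reagent 4 (not isolated)
Conditions: Mg, THF, 40 °C; then 3, 0 °C; 1 M HCl
Reagents that add atoms: none
Why: Magnesium insertion into the aryl bromide followed by Weinreb ketone synthesis; the chelated tetrahedral adduct persists until acidic work-up, so no tertiary alcohol should form and the benzyl ether is untouched.

Step 3
Reactants: 5 1-[3-(benzyloxy)-4-methoxyphenyl]propan-1-one
Product: 7 (1Z)-1-[3-(benzyloxy)-4-methoxyphenyl]prop-1-en-1-yl trifluoromethanesulfonate, via potassium (Z)-enolate 6 (not isolated)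
Conditions: KN(SiMe3)2, THF, −78 °C; then PhNTf2, −78 to 0 °C; aq. NH4Cl
Reagents that add atoms: N-phenylbis(trifluoromethanesulfonimide), O=S(=O)(N(c1ccccc1)S(=O)(=O)C(F)(F)F)C(F)(F)F
Why: Kinetic deprotonation of an aryl ethyl ketone gives the enolate with methyl cis to oxygen, because the other geometry suffers allylic strain between methyl and aryl; O-sulfonylation (enol triflate formation) freezes that geometry, which later dictates C3.

Step 4
Reactants: 8 methyl 2-bromo-4,5-dimethoxybenzoate; 7 (1Z)-1-[3-(benzyloxy)-4-methoxyphenyl]prop-1-en-1-yl trifluoromethanesulfonate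
Product: 10 methyl 2-{(1Z)-1-[3-(benzyloxy)-4-methoxyphenyl]prop-1-en-1-yl}-4,5-dimethoxybenzoate, via aryl pinacol boronate 9 (not isolated)
Conditions: B2pin2 (1.05 equiv), PdCl2(dppf) (3 mol%), KOAc, 1,4-dioxane, 90 °C; then 7, aq. K3PO4, 70 °C
Reagents that add atoms: none
Why: One-pot Miyaura borylation of the aryl bromide and Suzuki–Miyaura coupling of the resulting boronate with the alkenyl triflate under one palladium catalyst; every step at the alkenyl carbon proceeds with retention, so ring A ends cis to the methyl (Z), and the mild bases should not hydrolyse the hindered methyl ester.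

Step 5
Reactants: 10 methyl 2-{(1Z)-1-[3-(benzyloxy)-4-methoxyphenyl]prop-1-en-1-yl}-4,5-dimethoxybenzoate; 11 methyl propanoate
Product: 13 methyl 3-(2-{(1Z)-1-[3-(benzyloxy)-4-methoxyphenyl]prop-1-en-1-yl}-4,5-dimethoxyphenyl)-2-methyl-3-oxopropanoate (racemic at C2), via lithium ester enolate 12 (not isolated)
Conditions: 11 (3.3 equiv), LiN(iPr)2 (3.0 equiv), THF, −78 °C; then 10, −78 to −20 °C; 1 M HCl
Reagents that add atoms: none
Why: Crossed Claisen condensation; 10 has no alpha-hydrogen and can only be the acceptor, and deprotonation of the beta-keto ester product by a second equivalent of enolate drives the reaction; the slight excess of 11 over the amide base leaves no free amide to deprotonate the allylic methyl, so the alkene geometry should hold.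

Step 6
Reactants: 13 methyl 3-(2-{(1Z)-1-[3-(benzyloxy)-4-methoxyphenyl]prop-1-en-1-yl}-4,5-dimethoxyphenyl)-2-methyl-3-oxopropanoate
Product: 15 methyl 2-bromo-3-(2-{(1Z)-1-[3-(benzyloxy)-4-methoxyphenyl]prop-1-en-1-yl}-4,5-dimethoxyphenyl)-2-methyl-3-oxopropanoate (racemic), via sodium enolate 14 (not isolated)
Conditions: NaH (1.05 equiv), THF, 0 °C; then NBS (1.0 equiv), −78 °C; aq. NH4Cl; used without delay
Reagents that add atoms: N-bromosuccinimide, O=C1CCC(=O)N1Br
Why: Electrophilic alpha-bromination of a preformed beta-keto ester enolate; the anion should react with NBS at −78 °C far faster than the neutral diarylalkene or the alkoxyarenes, which secures chemoselectivity with one equivalent of reagent; the product is a mild positive-bromine donor and is therefore not stored.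

Step 7
Reactants: 15 methyl 2-bromo-3-(2-{(1Z)-1-[3-(benzyloxy)-4-methoxyphenyl]prop-1-en-1-yl}-4,5-dimethoxyphenyl)-2-methyl-3-oxopropanoate
Product: 16 methyl (2R,3R,4R)-4-[3-(benzyloxy)-4-methoxyphenyl]-6,7-dimethoxy-2,3-dimethyl-1-oxo-1,2,3,4-tetrahydronaphthalene-2-carboxylate
Conditions: Mg(ClO4)2 (1.1 equiv), (S,S)-tBu-box (1.2 equiv), 4 Å MS, toluene/CH2Cl2, −78 °C; Et3B (1 M in hexane), air; Bu3SnH (1.3 equiv) by syringe pump
Reagents that add atoms: none
Why: Ethyl radicals from Et3B and oxygen start a tin chain in which Bu3Sn• abstracts bromine from 15, giving a tertiary C2 radical that is held as a two-point chelate between the ketone and ester oxygens and the magnesium bis(oxazoline) complex. The closest known reaction type is the Lewis-acid-templated enantioselective radical cyclisation of unsaturated alpha-bromo-beta-keto esters under Mg(ClO4)2 and a bis(oxazoline), run here with the tin hydride termination familiar from magnesium bis(oxazoline)-controlled radical additions. Ring B closes 6-endo-trig: attack at the methyl-bearing alkene carbon C3 leaves a doubly benzylic radical at C4, whereas the 5-exo path would have to attack the fully substituted diaryl carbon. C2 is controlled by the ligand, whose tert-butyl group shields one face of the planar chelated radical, and the ester stays in the chelate plane and becomes pseudo-equatorial, giving (2R). C3 follows from the half-chair closure together with the (Z) geometry, which places the C3 methyl pseudo-axial, anti to the C2 methyl and clear of the C4 aryl group, giving (3R); the (E)-isomer would deliver the opposite C3 configuration, which is why a single geometric isomer is required. C4 is set when Bu3SnH transfers hydrogen to the cyclised diarylmethyl radical anti to the adjacent pseudo-axial C3 methyl, giving the cis methyl/aryl pair (4R). The step needs ring closure to outrun hydrogen transfer to the uncyclised C2 radical and needs all substrate to react as the chiral chelate; slow addition of Bu3SnH keeps its concentration low, Lewis-acid activation makes the electrophilic radical add quickly to the electron-rich alkene, and a full equivalent of the chiral complex suppresses the unbound pathway.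

Step 8
Reactants: 16 methyl (2R,3R,4R)-4-[3-(benzyloxy)-4-methoxyphenyl]-6,7-dimethoxy-2,3-dimethyl-1-oxo-1,2,3,4-tetrahydronaphthalene-2-carboxylate
Product: 18 (2S,3R,4R)-4-[3-(benzyloxy)-4-methoxyphenyl]-6,7-dimethoxy-2,3-dimethyl-3,4-dihydronaphthalen-1(2H)-one, via lithium enolate 17 (not isolated)
Conditions: LiCl (3 equiv), H2O (2 equiv), DMSO, 140 °C, N2
Reagents that add atoms: none
Why: Krapcho dealkoxycarbonylation; chloride demethylates the ester by SN2, the beta-keto carboxylate loses CO2 to the enolate, and protonation, reversible in the hot slightly basic medium, should settle C2 with the 2-methyl equatorial and trans to the 3-methyl; C3 and C4 bear no acidic hydrogen here and are unchanged.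

Step 9
Reactants: 18 (2S,3R,4R)-4-[3-(benzyloxy)-4-methoxyphenyl]-6,7-dimethoxy-2,3-dimethyl-3,4-dihydronaphthalen-1(2H)-one
Product: 19 (2S,3R,4R)-4-(3-hydroxy-4-methoxyphenyl)-6,7-dimethoxy-2,3-dimethyl-3,4-dihydronaphthalen-1(2H)-one
Conditions: H2 (1 atm), Pd/C (10 wt%), EtOAc, rt
Reagents that add atoms: none
Why: Hydrogenolysis of the aryl benzyl ether; under neutral conditions at atmospheric pressure the aryl ketone (deactivated by the para-methoxy group) and the C4–H bond should not be reduced, and no stereocentre is touched.

## Compound list

1 | 5-bromo-2-methoxyphenol | COc1ccc(Br)cc1O | starting material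
2 | 2-(benzyloxy)-4-bromo-1-methoxybenzene | COc1ccc(Br)cc1OCc1ccccc1 | intermediate
3 | N-methoxy-N-methylpropanamide | CCC(=O)N(C)OC | starting material
4 | [3-(benzyloxy)-4-methoxyphenyl]magnesium bromide (not isolated) | COc1ccc([Mg]Br)cc1OCc1ccccc1 | intermediate
5 | 1-[3-(benzyloxy)-4-methoxyphenyl]propan-1-one | CCC(=O)c1ccc(OC)c(OCc2ccccc2)c1 | intermediate
6 | potassium (1Z)-1-[3-(benzyloxy)-4-methoxyphenyl]prop-1-en-1-olate (not isolated) | [K+].C/C=C(/c1ccc(OC)c(OCc2ccccc2)c1)[O-] | intermediate
7 | (1Z)-1-[3-(benzyloxy)-4-methoxyphenyl]prop-1-en-1-yl trifluoromethanesulfonate | C/C=C(/c1ccc(OC)c(OCc2ccccc2)c1)OS(=O)(=O)C(F)(F)F | intermediate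
8 | methyl 2-bromo-4,5-dimethoxybenzoate | COC(=O)c1cc(OC)c(OC)cc1Br | starting material
9 | methyl 4,5-dimethoxy-2-(4,4,5,5-tetramethyl-1,3,2-dioxaborolan-2-yl)benzoate (not isolated) | COC(=O)c1cc(OC)c(OC)cc1B1OC(C)(C)C(C)(C)O1 | intermediate
10 | methyl 2-{(1Z)-1-[3-(benzyloxy)-4-methoxyphenyl]prop-1-en-1-yl}-4,5-dimethoxybenzoate | C/C=C(/c1ccc(OC)c(OCc2ccccc2)c1)c1cc(OC)c(OC)cc1C(=O)OC | intermediate
11 | methyl propanoate | CCC(=O)OC | starting material
12 | lithium enolate of methyl propanoate, geometry immaterial (not isolated) | [Li+].CC=C([O-])OC | intermediate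
13 | methyl 3-(2-{(1Z)-1-[3-(benzyloxy)-4-methoxyphenyl]prop-1-en-1-yl}-4,5-dimethoxyphenyl)-2-methyl-3-oxopropanoate, racemic at C2 | C/C=C(/c1ccc(OC)c(OCc2ccccc2)c1)c1cc(OC)c(OC)cc1C(=O)C(C)C(=O)OC | intermediate
14 | sodium enolate of 13, (Z)-alkene retained (not isolated) | [Na+].C/C=C(/c1ccc(OC)c(OCc2ccccc2)c1)c1cc(OC)c(OC)cc1C([O-])=C(C)C(=O)OC | intermediate
15 | methyl 2-bromo-3-(2-{(1Z)-1-[3-(benzyloxy)-4-methoxyphenyl]prop-1-en-1-yl}-4,5-dimethoxyphenyl)-2-methyl-3-oxopropanoate, racemic at the bromide carbon | C/C=C(/c1ccc(OC)c(OCc2ccccc2)c1)c1cc(OC)c(OC)cc1C(=O)C(C)(Br)C(=O)OC | intermediate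
16 | methyl (2R,3R,4R)-4-[3-(benzyloxy)-4-methoxyphenyl]-6,7-dimethoxy-2,3-dimethyl-1-oxo-1,2,3,4-tetrahydronaphthalene-2-carboxylate | O=C1[C@](C)(C(=O)OC)[C@H](C)[C@H](c3ccc(OC)c(OCc4ccccc4)c3)c2cc(OC)c(OC)cc12 | intermediate
17 | lithium (3R,4R)-4-[3-(benzyloxy)-4-methoxyphenyl]-6,7-dimethoxy-2,3-dimethyl-3,4-dihydronaphthalen-1-olate (not isolated) | [Li+].[O-]C1=C(C)[C@H](C)[C@H](c3ccc(OC)c(OCc4ccccc4)c3)c2cc(OC)c(OC)cc12 | intermediate
18 | (2S,3R,4R)-4-[3-(benzyloxy)-4-methoxyphenyl]-6,7-dimethoxy-2,3-dimethyl-3,4-dihydronaphthalen-1(2H)-one | COc1ccc([C@@H]2c3cc(OC)c(OC)cc3C(=O)[C@@H](C)[C@@H]2C)cc1OCc1ccccc1 | intermediate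
19 | (2S,3R,4R)-4-(3-hydroxy-4-methoxyphenyl)-6,7-dimethoxy-2,3-dimethyl-3,4-dihydronaphthalen-1(2H)-one | COc1ccc([C@@H]2c3cc(OC)c(OC)cc3C(=O)[C@@H](C)[C@@H]2C)cc1O | target

## Step count and least certain steps

Total: 9 steps. Longest linear sequence: 9 steps (1 to 19; compounds 3, 8 and 11 enter as purchased materials).

Step 7 (key step). Three processes are the most likely to fail. The first is premature hydrogen transfer from Bu3SnH to the electrophilic C2 radical before ring closure, which only returns 13. The second is erosion of enantioface control if some substrate cyclises outside the chiral chelate. The third is imperfect facial selectivity of hydrogen delivery at C4, because the face that must be attacked is flanked by the syn-axial C2 methyl. The fallback gives up catalyst control of absolute configuration and keeps the ring construction. Starting from 15, the same tin hydride cyclisation is run with Mg(ClO4)2 and no chiral ligand at −40 °C, to give the racemic methyl (2R*,3R*,4R*)-4-[3-(benzyloxy)-4-methoxyphenyl]-6,7-dimethoxy-2,3-dimethyl-1-oxotetralin-2-carboxylate F1. Krapcho dealkoxycarbonylation as in step 8 gives the racemic 2,3-trans-3,4-cis ketone F2. F2 is resolved by preparative chromatography on a chiral stationary phase, and the route is rejoined at 18.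

Step 5. Acylation of the ester enolate by the hindered, electron-rich benzoate may be slow, which would let the propanoate enolate condense with itself. The fallback replaces the ester acceptor by an activated acyl donor. From 10, saponification (LiOH, THF/MeOH/H2O) gives 2-{(1Z)-1-[3-(benzyloxy)-4-methoxyphenyl]prop-1-en-1-yl}-4,5-dimethoxybenzoic acid F3. 1,1'-Carbonyldiimidazole converts it into the acyl imidazolide F4. C-acylation of the magnesium enolate of potassium methyl methylmalonate (MgCl2, Et3N, MeCN) with decarboxylation on acidic work-up rejoins the route at 13.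

Step 6. Bromine may be transferred to the electron-rich alkene or arenes, either from the reagent or later from the product itself, which is a positive-halogen donor. The fallback changes the radical precursor. From 13, the same sodium enolate is chlorinated with N-chlorosuccinimide to the alpha-chloro-beta-keto ester, methyl 2-chloro-3-(2-{(1Z)-1-[3-(benzyloxy)-4-methoxyphenyl]prop-1-en-1-yl}-4,5-dimethoxyphenyl)-2-methyl-3-oxopropanoate F5. This is a far weaker halogen donor. Its doubly activated tertiary C–Cl bond should still be abstracted by Bu3Sn• under the step 7 conditions with initiation at −40 °C, rejoining the route at 16.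

Step 3. Enolisation may be incompletely selective, or some geometric leakage may occur on triflation. Any (E)-isomer would pass directly into loss of enantiomeric purity at C3. The fallback builds the alkene by a different stereodefining principle. From 2, bromine–lithium exchange (n-BuLi, −78 °C), B(OiPr)3 and acidic work-up give [3-(benzyloxy)-4-methoxyphenyl]boronic acid F6. Mono-Suzuki coupling with 1,1-dibromoprop-1-ene, in which the bromide trans to the methyl reacts first, gives (1Z)-1-bromo-1-[3-(benzyloxy)-4-methoxyphenyl]prop-1-ene F7. A second Suzuki coupling with 9, prepared from 8 as in the first half of step 4, rejoins the route at 10.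

Step 4. In the one-pot sequence the ortho-ester boronate may protodeboronate, or residual B2pin2 may borylate the triflate and lead to its homocoupling. The fallback reverses the roles of the partners. From 7, Miyaura borylation (B2pin2, PdCl2(dppf), KOPh, toluene, 50 °C) gives the isolated alkenyl boronate, 2-{(1E)-1-[3-(benzyloxy)-4-methoxyphenyl]prop-1-en-1-yl}-4,4,5,5-tetramethyl-1,3,2-dioxaborolane F8. Suzuki coupling of F8 with 8 (Pd(PPh3)4, aq. K3PO4, dioxane) rejoins the route at 10.

## Further compounds

F1 | step 7 | racemic methyl (2R*,3R*,4R*)-4-[3-(benzyloxy)-4-methoxyphenyl]-6,7-dimethoxy-2,3-dimethyl-1-oxo-1,2,3,4-tetrahydronaphthalene-2-carboxylate (one enantiomer drawn) | O=C1[C@](C)(C(=O)OC)[C@H](C)[C@H](c3ccc(OC)c(OCc4ccccc4)c3)c2cc(OC)c(OC)cc12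
F2 | step 7 | racemic (2S*,3R*,4R*)-4-[3-(benzyloxy)-4-methoxyphenyl]-6,7-dimethoxy-2,3-dimethyl-3,4-dihydronaphthalen-1(2H)-one (one enantiomer drawn) | COc1ccc([C@@H]2c3cc(OC)c(OC)cc3C(=O)[C@@H](C)[C@@H]2C)cc1OCc1ccccc1
F3 | step 5 | 2-{(1Z)-1-[3-(benzyloxy)-4-methoxyphenyl]prop-1-en-1-yl}-4,5-dimethoxybenzoic acid | C/C=C(/c1ccc(OC)c(OCc2ccccc2)c1)c1cc(OC)c(OC)cc1C(=O)O
F4 | step 5 | (2-{(1Z)-1-[3-(benzyloxy)-4-methoxyphenyl]prop-1-en-1-yl}-4,5-dimethoxyphenyl)(1H-imidazol-1-yl)methanone | C/C=C(/c1ccc(OC)c(OCc2ccccc2)c1)c1cc(OC)c(OC)cc1C(=O)n1ccnc1
F5 | step 6 | methyl 2-chloro-3-(2-{(1Z)-1-[3-(benzyloxy)-4-methoxyphenyl]prop-1-en-1-yl}-4,5-dimethoxyphenyl)-2-methyl-3-oxopropanoate, racemic | C/C=C(/c1ccc(OC)c(OCc2ccccc2)c1)c1cc(OC)c(OC)cc1C(=O)C(C)(Cl)C(=O)OC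
F6 | step 3 | [3-(benzyloxy)-4-methoxyphenyl]boronic acid | OB(O)c1ccc(OC)c(OCc2ccccc2)c1
F7 | step 3 | (1Z)-1-bromo-1-[3-(benzyloxy)-4-methoxyphenyl]prop-1-ene | C/C=C(/c1ccc(OC)c(OCc2ccccc2)c1)Br
F8 | step 4 | 2-{(1E)-1-[3-(benzyloxy)-4-methoxyphenyl]prop-1-en-1-yl}-4,4,5,5-tetramethyl-1,3,2-dioxaborolane | C/C=C(/c1ccc(OC)c(OCc2ccccc2)c1)B1OC(C)(C)C(C)(C)O1
A1 | alternative 1 | cis-fused 4-[3-(benzyloxy)-4-methoxyphenyl]-6,7-dimethoxy-2,3-dimethyl-3,4,4a,5,8,8a-hexahydronaphthalen-1(2H)-one, C2/C3/C4 as in 18, ring-fusion hydrogens syn to the aryl group | O=C1[C@@H](C)[C@H](C)[C@H](c3ccc(OC)c(OCc4ccccc4)c3)[C@H]2CC(OC)=C(OC)C[C@@H]12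
A2 | alternative 1 | 4-[3-(benzyloxy)-4-methoxyphenyl]-5,6-dimethylcyclohex-2-en-1-one, 5-methyl cis to the aryl group and trans to the 6-methyl | O=C1[C@@H](C)[C@H](C)[C@H](c2ccc(OC)c(OCc3ccccc3)c2)C=C1
A3 | alternative 1 | 2,3-dimethoxybuta-1,3-diene | C=C(OC)C(=C)OC
A4 | alternative 2 | all-cis 1-hydroxy-4-[3-(benzyloxy)-4-methoxyphenyl]-6,7-dimethoxytetralin fused at C2/C3 to the (menthyloxy)butanolide | O[C@@H]1[C@@H]2C(=O)O[C@@H](O[C@@H]4C[C@H](C)CC[C@H]4C(C)C)[C@@H]2[C@H](c5ccc(OC)c(OCc6ccccc6)c5)c3cc(OC)c(OC)cc31
A5 | alternative 2 | 2-{[3-(benzyloxy)-4-methoxyphenyl]methyl}-4,5-dimethoxybenzaldehyde | O=Cc1cc(OC)c(OC)cc1Cc1ccc(OC)c(OCc2ccccc2)c1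
A6 | alternative 2 | (5R)-5-[(1R,2S,5R)-menthyloxy]furan-2(5H)-one | O=C1O[C@@H](O[C@@H]2C[C@H](C)CC[C@H]2C(C)C)C=C1
A7 | alternative 3 | (3S,4R)-4-[3-(benzyloxy)-4-methoxyphenyl]-6,7-dimethoxy-3-methyl-3,4-dihydronaphthalen-1(2H)-one | O=C1C[C@H](C)[C@H](c3ccc(OC)c(OCc4ccccc4)c3)c2cc(OC)c(OC)cc12
A8 | alternative 3 | 2-{(1R)-1-[3-(benzyloxy)-4-methoxyphenyl]-2-methylprop-2-en-1-yl}-4,5-dimethoxybenzaldehyde | C=C(C)[C@H](c1ccc(OC)c(OCc2ccccc2)c1)c1cc(OC)c(OC)cc1C=O
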